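## Retrosynthetic overview

1. Feature: in the furan ring (O1–C2–C3–C3a–C7a), C3 carries two carbons at carbonyl level, namely C2 (bonded to O1 and the resorcinol ring) and the formyl carbon. If O1 is moved from C2 to the formyl carbon, the skeleton becomes a 3-aroylbenzofuran-2(3H)-one. The aldehyde carbon can therefore travel as a lactone carbonyl, and no formylation at C3 is needed.
2. Endgame: MOM removal; CHO from CO2Me by reduction and oxidation; C5 prenyl by aromatic Claisen shift of a 4-O-(1,1-dimethylallyl) ether, whose other ortho carbon is the ring-fusion atom C3a. The ether is made from the 4-phenol and 3-chloro-3-methylbut-1-yne.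
3. Key disconnection: the O1–C2 bond of the 2-arylbenzofuran-3-carboxylate. It is formed from the 3-aroyl lactone by methanolysis of the lactone and reclosure of the freed phenol on the aryl ketone.
4. The aroyl lactone comes from C3 acylation of 6-methoxy-4-silyloxybenzofuran-2(3H)-one with the imidazolide of 2,4-bis(methoxymethoxy)benzoic acid. The lactone comes from 2',6'-dihydroxy-4'-methoxyacetophenone by oxidative 1,2-aryl shift to the arylacetate.
5. Ring order: both benzene rings are bought. The five-membered lactone ring is closed first (step 3), then opened and replaced by the furan ring (step 8).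

Key step: step 8

Remark: the target has no stereocentre, and its only acyclic C=C bears two identical methyl groups, so no configuration has to be set. The 3-aroyl lactone is drawn as its racemic keto tautomer, although it should be largely enolised.

## Route

Step 1
Reactants: 1 2',6'-dihydroxy-4'-methoxyacetophenone
Product: 2 2',6'-bis(benzyloxy)-4'-methoxyacetophenone
Conditions: BnBr (2.4 equiv), K2CO3 (3 equiv), DMF, 70 °C
Reagents that add atoms: benzyl bromide, BrCc1ccccc1
Why: Williamson etherification: carbonate in warm DMF deprotonates both chelated ortho-hydroxyls, and benzyl ethers are chosen because they withstand the nitric acid released in step 2 and can be removed by hydrogenolysis while the molecule still holds no alkene.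

Step 2
Reactants: 2 2',6'-bis(benzyloxy)-4'-methoxyacetophenone
Product: 3 methyl 2-[2,6-bis(benzyloxy)-4-methoxyphenyl]acetate
Conditions: Tl(NO3)3·3H2O (1.1 equiv), MeOH–HC(OMe)3 (1:1), 0 °C → rt
Reagents that add atoms: methanol, CO
Why: Oxidative 1,2-aryl migration of an aryl methyl ketone with Tl(NO3)3: the enol ether formed in the orthoformate medium is oxythallated at the methyl carbon and the very electron-rich aryl group migrates to it as monovalent thallium departs, which turns ArCOCH3 into ArCH2CO2Me with the ring substitution pattern fixed by the starting material.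

Step 3
Reactants: 3 methyl 2-[2,6-bis(benzyloxy)-4-methoxyphenyl]acetate
Product: 5 4-hydroxy-6-methoxybenzofuran-2(3H)-one, via dihydroxy ester 4 (not isolated)
Conditions: H2 (1 atm), Pd/C, EtOAc, rt; filter; then p-TsOH·H2O (5 mol%), toluene, reflux with removal of MeOH
Reagents that add atoms: none
Why: Hydrogenolysis of the benzyl ethers followed by acid-catalysed lactonisation (intramolecular transesterification, 5-exo-trig) driven by removal of methanol; the two phenols of 4 are related by symmetry, so only one lactone can form and one hydroxyl is left free at C4.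

Step 4
Reactants: 5 4-hydroxy-6-methoxybenzofuran-2(3H)-one
Product: 6 6-methoxy-4-(triisopropylsilyloxy)benzofuran-2(3H)-one
Conditions: i-Pr3SiCl (1.2 equiv), imidazole (2.5 equiv), DMF, rt
Reagents that add atoms: triisopropylsilyl chloride, CC(C)[Si](Cl)(C(C)C)C(C)C
Why: Imidazole-promoted silylation of the only hydroxyl group, needed because a free phenol would be aroylated in step 7; imidazole is too weak a base to enolise the lactone appreciably and the bulky aryl silyl ether tolerates amide bases and short contact with methoxide.

Step 5
Reactants: 7 2,4-dihydroxybenzoic acid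
Product: 8 methoxymethyl 2,4-bis(methoxymethoxy)benzoate
Conditions: MOMCl (4.5 equiv), i-Pr2NEt (5 equiv), CH2Cl2, 0 °C → reflux
Reagents that add atoms: chloromethyl methyl ether, COCCl
Why: Alkylation of the carboxylate and both phenols with an α-chloro ether (SN1-like, through the oxocarbenium ion), which also reaches the hydrogen-bonded 2-OH on warming; MOM ethers are chosen because they survive enolates, fluoride, hydride, hydrogenation and 130 °C and leave at the end without reductive or Lewis acidic conditions that would harm the prenyl group.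

Step 6
Reactants: 8 methoxymethyl 2,4-bis(methoxymethoxy)benzoate
Product: 9 2,4-bis(methoxymethoxy)benzoic acid
Conditions: LiOH (3 equiv), THF–H2O, 40 °C; then 1 M HCl to pH 4, 0 °C
Reagents that add atoms: water (delivered as hydroxide), O
Why: Saponification: the acetal-type MOM ester is far more electrophilic than any other group in 8 and the aryl MOM ethers are inert to base, while cold acidification only to pH 4 protonates the carboxylate without hydrolysing them.

Step 7
Reactants: 6 6-methoxy-4-(triisopropylsilyloxy)benzofuran-2(3H)-one; 9 2,4-bis(methoxymethoxy)benzoic acid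
Product: 11 3-[2,4-bis(methoxymethoxy)benzoyl]-6-methoxy-4-(triisopropylsilyloxy)benzofuran-2(3H)-one (racemic keto form shown; largely enolised), via acyl imidazole 10 (not isolated)
Conditions: flask A: 9 (1.1 equiv), CDI (1.05 equiv), THF, rt; flask B: 6, LiN(SiMe3)2 (1.1 equiv), THF, −78 °C, Ar; A into B, −78 °C → rt; AcOH quench
Reagents that add atoms: 1,1'-carbonyldiimidazole, O=C(n1ccnc1)n1ccnc1 (supplies the imidazolyl group of 10; none of its atoms stays in 11)
Why: Crossed Claisen-type C-acylation of a lactone enolate by an acyl imidazole: C3 is the only acidic carbon of 6, O-acylation is reversible because an enol ester is itself an acyl donor toward the imidazolide present, C-acylation becomes irreversible when imidazolide deprotonates 11 to its chelated lithium enolate, and CDI activates 9 without any acid that would strip the MOM groups.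

Step 8
Reactants: 11 3-[2,4-bis(methoxymethoxy)benzoyl]-6-methoxy-4-(triisopropylsilyloxy)benzofuran-2(3H)-one
Product: 14 methyl 2-[2,4-bis(methoxymethoxy)phenyl]-6-methoxy-4-(triisopropylsilyloxy)benzofuran-3-carboxylate, via phenol keto ester 12 (not isolated), via cyclic hemiketal 13 (not isolated)
Conditions: NaOMe (0.2 equiv), MeOH–THF, 0 °C → rt; then AcOH (excess), 60 °C
Reagents that add atoms: methanol, CO
Why: Compound 11 is a vinylogous acid and binds the methoxide as its enolate, so ring opening should run through the small equilibrium share of keto lactone and free methoxide: addition to the strained aryl-ester (lactone) carbonyl and departure of the ring oxygen as phenoxide give phenol β-keto ester 12. The freed phenol oxygen adds to the aryl ketone carbon, the future C2, in a 5-exo-trig closure (new O1–C2 bond) to hemiketal 13, acetic acid ionises the tertiary C2–OH to an oxocarbenium ion stabilised by the 2,4-dialkoxyphenyl group, and loss of the acidic C3–H gives the aromatic furan of 14, which makes the sequence irreversible and also drains any 11 left at the quench through the acetate buffer. The closest known reaction type is the solvolytic rearrangement of simple 3-acylbenzofuran-2(3H)-ones into 2-substituted benzofuran-3-carboxylic acids and esters. The stereocentres at C3 of 11 and 12 and at C2 and C3 of 13 are transient and are erased on aromatisation, so none needs control. The selectivity needed is attack at the lactone carbonyl instead of the ketone (retro-Claisen loss of the aroyl group); the ketone is shielded by the ortho-OMOM group and deactivated by two donor oxygens whereas the lactone is a strained phenyl-type ester, and the substoichiometric base, 0 °C and the early acidic quench keep free methoxide scarce. Since the opened arene bears oxygen on both carbons ortho to the side chain in a symmetric pattern, premature loss of the silyl group would only lead to 15, the product of the next step.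

Step 9
Reactants: 14 methyl 2-[2,4-bis(methoxymethoxy)phenyl]-6-methoxy-4-(triisopropylsilyloxy)benzofuran-3-carboxylate
Product: 15 methyl 2-[2,4-bis(methoxymethoxy)phenyl]-4-hydroxy-6-methoxybenzofuran-3-carboxylate
Conditions: Bu4NF (1.2 equiv), AcOH (1.2 equiv), THF, 0 °C
Reagents that add atoms: none
Why: Fluoride-induced cleavage of the aryl silyl ether driven by the strong Si–F bond; the acetic acid buffer keeps the medium from becoming basic enough to touch the methyl ester and MOM ethers are inert to fluoride.

Step 10
Reactants: 15 methyl 2-[2,4-bis(methoxymethoxy)phenyl]-4-hydroxy-6-methoxybenzofuran-3-carboxylate; 16 3-chloro-3-methylbut-1-yne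
Product: 17 methyl 2-[2,4-bis(methoxymethoxy)phenyl]-6-methoxy-4-(2-methylbut-3-yn-2-yloxy)benzofuran-3-carboxylate
Conditions: DBU (1.5 equiv), CuCl2·2H2O (1 mol%), MeCN, 0 °C → rt
Reagents that add atoms: none
Why: Copper-catalysed propargylic etherification: DBU forms the phenoxide and the copper acetylide of 16 ionises to an allenylidene-type electrophile that the phenoxide captures at the tertiary carbon, so no SN2 attack at a tertiary centre is required, and the gap between the C3 and C4 substituents of a 5/6-fused system is wider than a naphthalene peri gap.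

Step 11
Reactants: 17 methyl 2-[2,4-bis(methoxymethoxy)phenyl]-6-methoxy-4-(2-methylbut-3-yn-2-yloxy)benzofuran-3-carboxylate
Product: 18 methyl 2-[2,4-bis(methoxymethoxy)phenyl]-6-methoxy-4-(2-methylbut-3-en-2-yloxy)benzofuran-3-carboxylate
Conditions: H2 (1 atm, stopped after 1 equiv), Pd/CaCO3 poisoned with Pb(OAc)2, quinoline, EtOAc, rt
Reagents that add atoms: none
Why: Lindlar-type semihydrogenation: the poisoned palladium surface adds one equivalent of hydrogen to the terminal alkyne and releases the alkene, and nothing else in 17 is reducible under these conditions.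

Step 12
Reactants: 18 methyl 2-[2,4-bis(methoxymethoxy)phenyl]-6-methoxy-4-(2-methylbut-3-en-2-yloxy)benzofuran-3-carboxylate
Product: 20 methyl 2-[2,4-bis(methoxymethoxy)phenyl]-4-hydroxy-6-methoxy-5-(3-methylbut-2-en-1-yl)benzofuran-3-carboxylate, via cyclohexadienone 19 (not isolated)
Conditions: PhNEt2, 130 °C, Ar
Reagents that add atoms: none
Why: Aromatic Claisen rearrangement: the [3,3] shift inverts the 1,1-dimethylallyl unit into a prenyl group on the only free ortho carbon C5 (the other ortho position is ring-fusion carbon C3a), dienone 19 tautomerises at once to the phenol, the gem-dimethyl group lowers the temperature needed, and the basic solvent suppresses acid-induced ionisation of the tertiary ether and chroman closure.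

Step 13
Reactants: 20 methyl 2-[2,4-bis(methoxymethoxy)phenyl]-4-hydroxy-6-methoxy-5-(3-methylbut-2-en-1-yl)benzofuran-3-carboxylate
Product: 21 2-[2,4-bis(methoxymethoxy)phenyl]-3-(hydroxymethyl)-6-methoxy-5-(3-methylbut-2-en-1-yl)benzofuran-4-ol
Conditions: LiAlH4 (2.5 equiv), THF, 0 °C; Na2SO4·10H2O quench
Reagents that add atoms: none
Why: Hydride reduction of an ester: the first hydride deprotonates the 4-OH and the aluminium phenoxide formed sits next to the ester and delivers hydride to it, MOM ethers and the trisubstituted alkene are inert, and 0 °C avoids hydrogenolysis of the electron-rich heterobenzylic C–O bond.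

Step 14
Reactants: 21 2-[2,4-bis(methoxymethoxy)phenyl]-3-(hydroxymethyl)-6-methoxy-5-(3-methylbut-2-en-1-yl)benzofuran-4-ol
Product: 22 2-[2,4-bis(methoxymethoxy)phenyl]-4-hydroxy-6-methoxy-5-(3-methylbut-2-en-1-yl)benzofuran-3-carbaldehyde
Conditions: activated MnO2 (15 equiv), CH2Cl2, rt
Reagents that add atoms: none
Why: MnO2 oxidation selective for benzylic-type alcohols, as in the conversion of salicyl alcohols into salicylaldehydes; it stops at the aldehyde, leaves the prenyl group alone, and the meta-related oxygen pattern of the phenol ring offers no quinone outlet.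

Step 15
Reactants: 22 2-[2,4-bis(methoxymethoxy)phenyl]-4-hydroxy-6-methoxy-5-(3-methylbut-2-en-1-yl)benzofuran-3-carbaldehyde
Product: 23 2-(2,4-dihydroxyphenyl)-4-hydroxy-6-methoxy-5-(3-methylbut-2-en-1-yl)benzofuran-3-carbaldehyde (target)
Conditions: 3 M aq. HCl–THF (1:3), 45 °C
Reagents that add atoms: none
Why: Acid hydrolysis of the two aryl MOM acetals in a water-rich, methanol-free medium, so that the aldehyde and the freed 2'-OH cannot be trapped as a cyclic methyl acetal, while the 4-OH is tied up in a hydrogen bond to the formyl oxygen, which slows its acid-induced addition to the prenyl double bond.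

## Compound list

1 | 2',6'-dihydroxy-4'-methoxyacetophenone | CC(=O)c1c(O)cc(OC)cc1O | starting material
2 | 2',6'-bis(benzyloxy)-4'-methoxyacetophenone | CC(=O)c1c(OCc2ccccc2)cc(OC)cc1OCc1ccccc1 | intermediate
3 | methyl 2-[2,6-bis(benzyloxy)-4-methoxyphenyl]acetate | COC(=O)Cc1c(OCc2ccccc2)cc(OC)cc1OCc1ccccc1 | intermediate
4 | methyl 2-(2,6-dihydroxy-4-methoxyphenyl)acetate (not isolated) | COC(=O)Cc1c(O)cc(OC)cc1O | intermediate
5 | 4-hydroxy-6-methoxybenzofuran-2(3H)-one | O=C1Cc2c(O)cc(OC)cc2O1 | intermediate
6 | 6-methoxy-4-(triisopropylsilyloxy)benzofuran-2(3H)-one | O=C1Cc2c(O[Si](C(C)C)(C(C)C)C(C)C)cc(OC)cc2O1 | intermediate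
7 | 2,4-dihydroxybenzoic acid | O=C(O)c1ccc(O)cc1O | starting material
8 | methoxymethyl 2,4-bis(methoxymethoxy)benzoate | COCOC(=O)c1ccc(OCOC)cc1OCOC | intermediate
9 | 2,4-bis(methoxymethoxy)benzoic acid | O=C(O)c1ccc(OCOC)cc1OCOC | intermediate
10 | 1-[2,4-bis(methoxymethoxy)benzoyl]imidazole (not isolated) | O=C(c1ccc(OCOC)cc1OCOC)n1ccnc1 | intermediate
11 | 3-[2,4-bis(methoxymethoxy)benzoyl]-6-methoxy-4-(triisopropylsilyloxy)benzofuran-2(3H)-one (racemic; largely enolised) | O=C1Oc2cc(OC)cc(O[Si](C(C)C)(C(C)C)C(C)C)c2C1C(=O)c1ccc(OCOC)cc1OCOC | intermediate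
12 | methyl 3-[2,4-bis(methoxymethoxy)phenyl]-2-[2-hydroxy-4-methoxy-6-(triisopropylsilyloxy)phenyl]-3-oxopropanoate (racemic; not isolated) | COC(=O)C(C(=O)c1ccc(OCOC)cc1OCOC)c1c(O)cc(OC)cc1O[Si](C(C)C)(C(C)C)C(C)C | intermediate
13 | methyl 2-[2,4-bis(methoxymethoxy)phenyl]-2-hydroxy-6-methoxy-4-(triisopropylsilyloxy)-2,3-dihydrobenzofuran-3-carboxylate (diastereomer mixture, racemic; not isolated) | COC(=O)C1c2c(O[Si](C(C)C)(C(C)C)C(C)C)cc(OC)cc2OC1(O)c1ccc(OCOC)cc1OCOC | intermediate
14 | methyl 2-[2,4-bis(methoxymethoxy)phenyl]-6-methoxy-4-(triisopropylsilyloxy)benzofuran-3-carboxylate | COC(=O)c1c(-c2ccc(OCOC)cc2OCOC)oc2cc(OC)cc(O[Si](C(C)C)(C(C)C)C(C)C)c12 | intermediate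
15 | methyl 2-[2,4-bis(methoxymethoxy)phenyl]-4-hydroxy-6-methoxybenzofuran-3-carboxylate | COC(=O)c1c(-c2ccc(OCOC)cc2OCOC)oc2cc(OC)cc(O)c12 | intermediate
16 | 3-chloro-3-methylbut-1-yne | CC(C)(Cl)C#C | starting material
17 | methyl 2-[2,4-bis(methoxymethoxy)phenyl]-6-methoxy-4-(2-methylbut-3-yn-2-yloxy)benzofuran-3-carboxylate | COC(=O)c1c(-c2ccc(OCOC)cc2OCOC)oc2cc(OC)cc(OC(C)(C)C#C)c12 | intermediate
18 | methyl 2-[2,4-bis(methoxymethoxy)phenyl]-6-methoxy-4-(2-methylbut-3-en-2-yloxy)benzofuran-3-carboxylate | COC(=O)c1c(-c2ccc(OCOC)cc2OCOC)oc2cc(OC)cc(OC(C)(C)C=C)c12 | intermediate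
19 | methyl 2-[2,4-bis(methoxymethoxy)phenyl]-6-methoxy-5-(3-methylbut-2-en-1-yl)-4-oxo-4,5-dihydrobenzofuran-3-carboxylate (racemic; not isolated) | COC(=O)c1c(-c2ccc(OCOC)cc2OCOC)oc2C=C(OC)C(CC=C(C)C)C(=O)c12 | intermediate
20 | methyl 2-[2,4-bis(methoxymethoxy)phenyl]-4-hydroxy-6-methoxy-5-(3-methylbut-2-en-1-yl)benzofuran-3-carboxylate | COC(=O)c1c(-c2ccc(OCOC)cc2OCOC)oc2cc(OC)c(CC=C(C)C)c(O)c12 | intermediate
21 | 2-[2,4-bis(methoxymethoxy)phenyl]-3-(hydroxymethyl)-6-methoxy-5-(3-methylbut-2-en-1-yl)benzofuran-4-ol | OCc1c(-c2ccc(OCOC)cc2OCOC)oc2cc(OC)c(CC=C(C)C)c(O)c12 | intermediate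
22 | 2-[2,4-bis(methoxymethoxy)phenyl]-4-hydroxy-6-methoxy-5-(3-methylbut-2-en-1-yl)benzofuran-3-carbaldehyde | O=Cc1c(-c2ccc(OCOC)cc2OCOC)oc2cc(OC)c(CC=C(C)C)c(O)c12 | intermediate
23 | 2-(2,4-dihydroxyphenyl)-4-hydroxy-6-methoxy-5-(3-methylbut-2-en-1-yl)benzofuran-3-carbaldehyde | COc1cc2oc(-c3ccc(O)cc3O)c(C=O)c2c(O)c1CC=C(C)C | target

## Step count and risks

Total step count: 15.
Longest linear sequence: 13 (steps 1–4 and 7–15). The acid branch (steps 5 and 6) joins at step 7.

**Step 8 (key step).**
- What may go wrong:
  - The acidic substrate may hold all the base as an unreactive enolate, so that ring opening stalls.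
  - Retro-Claisen cleavage of the aroyl group may overtake methanolysis.
  - Dehydration of the hemiketal may be too slow under an acid mild enough for the MOM groups.
- Fallback: it avoids the lactone. It sets out from 3, together with 10 prepared as in step 7, and comes back to the route at 15.
  - The enolate of 3 (LiN(i-Pr)2, THF, −78 °C) is acylated with 10. This should give methyl 2-[2,6-bis(benzyloxy)-4-methoxyphenyl]-3-[2,4-bis(methoxymethoxy)phenyl]-3-oxopropanoate F1.
  - Hydrogenolysis (H2, Pd/C, EtOAc) should free methyl 3-[2,4-bis(methoxymethoxy)phenyl]-2-(2,6-dihydroxy-4-methoxyphenyl)-3-oxopropanoate F2.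
  - In F2 either of the two equivalent phenols closes on the ketone. Warming in AcOH completes the dehydration and gives 15 directly.

**Step 7.**
- What may go wrong:
  - The ambident enolate may be acylated on oxygen.
  - Conversion may be poor, because C3 is shielded by the neighbouring silyl ether and the acyl donor is electron-rich and ortho-substituted.
- Fallback: it accepts O-acylation and moves the acyl group afterwards. It sets out from 9 and 6 and comes back at 11.
  - 1-Chloro-N,N,2-trimethylpropenylamine in CH2Cl2 at 0 °C (neutral conditions) converts 9 into 2,4-bis(methoxymethoxy)benzoyl chloride F3.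
  - F3 is used at once with 6 and Et3N and should give the enol ester 6-methoxy-4-(triisopropylsilyloxy)benzofuran-2-yl 2,4-bis(methoxymethoxy)benzoate F4.
  - DMAP or 4-pyrrolidinopyridine then transfers the acyl group from oxygen to C3 through an acylpyridinium/enolate ion pair (Black rearrangement). This delivers 11.

**Step 10.**
- What may go wrong:
  - Etherification of the hydrogen-bonded phenol, flanked by the C3 ester, may be slow.
  - Loss of HCl from 16 or alkylation on ring carbon may then take over.
- Fallback: a Tsuji–Trost-type O-allylation with zerovalent palladium. It sets out from 15 and comes back at 18, so it replaces steps 10 and 11.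
  - Compound 15 is treated with tert-butyl 2-methylbut-3-en-2-yl carbonate (C=CC(C)(C)OC(=O)OC(C)(C)C) and Pd(PPh3)4 in THF at 0 °C.
  - Under kinetic control the phenoxide should attack the more substituted terminus of the π-allyl complex, which gives the tertiary ether 18 directly.

## Further compounds

F1 | step 8 | methyl 2-[2,6-bis(benzyloxy)-4-methoxyphenyl]-3-[2,4-bis(methoxymethoxy)phenyl]-3-oxopropanoate (racemic) | COC(=O)C(C(=O)c1ccc(OCOC)cc1OCOC)c1c(OCc2ccccc2)cc(OC)cc1OCc1ccccc1
F2 | step 8 | methyl 3-[2,4-bis(methoxymethoxy)phenyl]-2-(2,6-dihydroxy-4-methoxyphenyl)-3-oxopropanoate (racemic) | COC(=O)C(C(=O)c1ccc(OCOC)cc1OCOC)c1c(O)cc(OC)cc1O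
F3 | step 7 | 2,4-bis(methoxymethoxy)benzoyl chloride | O=C(Cl)c1ccc(OCOC)cc1OCOC
F4 | step 7 | 6-methoxy-4-(triisopropylsilyloxy)benzofuran-2-yl 2,4-bis(methoxymethoxy)benzoate | O=C(Oc1cc2c(O[Si](C(C)C)(C(C)C)C(C)C)cc(OC)cc2o1)c1ccc(OCOC)cc1OCOC
F0 | step 10 | none | none
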